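**Retrosynthetic overview**
1. Target ⇒ MOM removal ⇒ para-methoxylative dearomatisation of a 2-allyl-4-sec-alkyl-5-methoxyphenol under chiral aryl iodide (I/III) catalysis. This makes the C4–OMe bond and the quaternary centre last.
2. Phenol ⇒ C8–C(aryl) bond by a stereoinvertive Pd-catalysed sp3–sp2 Suzuki–Miyaura coupling of an enantioenriched secondary alkyltrifluoroborate with an aryl chloride that already carries the allyl group.
3. Trifluoroborate ⇒ Pt-catalysed enantioselective diboration of propene, then chemoselective Suzuki coupling of the primary C–B bond with MOM-protected 4-bromoguaiacol (from catechol).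
4. Aryl chloride ⇒ resorcinol by mono-methylation, para-chlorination, O-allylation/Claisen rearrangement and silylation.
5. Rings: none is built. Both six-membered rings enter as benzenediols, and the resorcinol ring becomes the cyclohexadienone in the penultimate step.

Assumption: the SMILES is read as (4S) at the ring carbon and (2R) in the side chain; MeI, MeOH, MOMCl, TIPSCl, B2pin2 and KHF2 are treated as reagents and are not numbered.

**Route**

Step 1
Reactants: 1 catechol
Product: 2 2-methoxyphenol (guaiacol)
Conditions: MeI (1.0 equiv), K2CO3, acetone, reflux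
Reagents that add atoms: iodomethane, CI
Why: Williamson ether synthesis with one equivalent of MeI alkylates the mono-phenoxide, and leftover diol and diether are removed by base extraction and distillation.

Step 2
Reactants: 2 2-methoxyphenol
Product: 3 4-bromo-2-methoxyphenol
Conditions: NBS, MeCN, 0 °C
Reagents that add atoms: N-bromosuccinimide, O=C1CCC(=O)N1Br
Why: In this electrophilic aromatic bromination the free OH is the strongest director, so bromine enters para to it.

Step 3
Reactants: 3 4-bromo-2-methoxyphenol
Product: 4 4-bromo-2-methoxy-1-(methoxymethoxy)benzene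
Conditions: MOMCl, i-Pr2NEt, CH2Cl2, 0 °C to rt
Reagents that add atoms: chloromethyl methyl ether, COCCl
Why: O-alkylation (MOM protection) installs an acetal that withstands hydroxide, fluoride, Pd catalysis and the later iodine(III) oxidation.

Step 4
Reactants: 5 propene
Product: 6 (S)-1,2-bis(4,4,5,5-tetramethyl-1,3,2-dioxaborolan-2-yl)propane
Conditions: B2pin2, Pt(dba)3 (1 mol %), 3,5-diisopropylphenyl-TADDOL phenylphosphonite (1.2 mol %, enantiomer giving (S)-6, checked by oxidising an aliquot to (S)-propane-1,2-diol), propene (1 atm), THF, 60 °C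
Reagents that add atoms: bis(pinacolato)diboron, CC1(C)OB(OC1(C)C)B1OC(C)(C)C(C)(C)O1
Why: Pt-catalysed enantioselective alkene diboration adds B–B syn across propene, and the chiral phosphonite selects the alkene face, which sets the stereocentre that becomes C8.

Step 5
Reactants: 4 4-bromo-2-methoxy-1-(methoxymethoxy)benzene; 6 (S)-1,2-bis(pinacolatoboryl)propane
Product: 7 (S)-2-{1-[3-methoxy-4-(methoxymethoxy)phenyl]propan-2-yl}-4,4,5,5-tetramethyl-1,3,2-dioxaborolane
Conditions: Pd(OAc)2 (2 mol %), RuPhos (2 mol %), KOH (3 equiv), THF/H2O 10:1, 70 °C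
Reagents that add atoms: none
Why: In this Suzuki–Miyaura coupling of a vicinal bis(boronate) the neighbouring boron speeds up transmetalation of the primary C–B bond only, so the secondary C–B stereocentre is untouched.

Step 6
Reactants: 7 (S)-secondary pinacol boronate
Product: 8 potassium (S)-trifluoro{1-[3-methoxy-4-(methoxymethoxy)phenyl]propan-2-yl}borate
Conditions: KHF2 (4.5 equiv), MeOH/H2O, rt; recrystallise
Reagents that add atoms: potassium hydrogen difluoride, [K+].[F-].F
Why: Ligand exchange at boron (boronate to trifluoroborate) does not touch the C–B bond, so configuration is retained, and crystallisation can raise the ee.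

Step 7
Reactants: 9 resorcinol
Product: 10 3-methoxyphenol
Conditions: MeI (1.0 equiv), K2CO3, acetone, reflux
Reagents that add atoms: iodomethane, CI
Why: Williamson mono-etherification of a symmetric diol gives a single mono-ether, which is separated from diol and diether by extraction and distillation.

Step 8
Reactants: 10 3-methoxyphenol
Product: 11 4-chloro-3-methoxyphenol
Conditions: SO2Cl2 (1.0 equiv), CHCl3, 0 °C to rt; chromatography
Reagents that add atoms: sulfuryl chloride, O=S(=O)(Cl)Cl
Why: In this electrophilic aromatic chlorination the position para to the free OH and ortho to OMe is the most activated open site, and the minor 6-chloro isomer is removed.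

Step 9
Reactants: 11 4-chloro-3-methoxyphenol; 12 allyl bromide
Product: 13 4-(allyloxy)-1-chloro-2-methoxybenzene
Conditions: K2CO3, acetone, reflux
Reagents that add atoms: none
Why: Williamson O-allylation of the phenoxide with a reactive allylic halide is clean in a polar aprotic medium.

Step 10
Reactants: 13 4-(allyloxy)-1-chloro-2-methoxybenzene
Product: 15 2-allyl-4-chloro-5-methoxyphenol, via ortho-dienone 14 (not isolated)
Conditions: PhNEt2, 195 °C, sealed tube
Reagents that add atoms: none
Why: In this aromatic Claisen [3,3] rearrangement with tautomerisation of 14, the chlorine pushes the methoxy methyl over the C–H between the two oxygens and a meta donor favours the site para to it, so allyl migrates para to OMe.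

Step 11
Reactants: 15 2-allyl-4-chloro-5-methoxyphenol
Product: 16 (2-allyl-4-chloro-5-methoxyphenoxy)triisopropylsilane
Conditions: TIPSCl, imidazole, DMF, rt
Reagents that add atoms: chlorotriisopropylsilane, CC(C)[Si](Cl)(C(C)C)C(C)C
Why: Silylation gives a bulky aryl silyl ether that avoids a para-phenoxide in the coupling and can be removed by fluoride while the MOM group stays.

Step 12
Reactants: 8 potassium (S)-secondary alkyltrifluoroborate; 16 (2-allyl-4-chloro-5-methoxyphenoxy)triisopropylsilane
Product: 18 (R)-{2-allyl-5-methoxy-4-[1-(3-methoxy-4-(methoxymethoxy)phenyl)propan-2-yl]phenoxy}triisopropylsilane, via secondary boronic acid 17 (not isolated)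
Conditions: P(t-Bu)3 Pd G3 (10 mol %), K2CO3 (3 equiv), PhMe/H2O 2:1, 100 °C
Reagents that add atoms: none
Why: In this stereospecific Suzuki–Miyaura coupling of an unactivated secondary alkylboron reagent, the bulky electron-rich monophosphine makes transmetalation go by backside attack with inversion and lets reductive elimination outrun β-hydride elimination, so (S)-8 gives the C8–aryl bond as (R)-18.

Step 13
Reactants: 18 (R)-TIPS ether
Product: 19 (R)-2-allyl-5-methoxy-4-{1-[3-methoxy-4-(methoxymethoxy)phenyl]propan-2-yl}phenol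
Conditions: TBAF (1.1 equiv), THF, 0 °C; H2O
Reagents that add atoms: none
Why: Fluoride desilylation of an aryl silyl ether is fast at 0 °C and leaves the MOM ether, the allyl group and C8 unchanged.

Step 14
Reactants: 19 (R)-phenol
Product: 20 (4S)-2-allyl-4,5-dimethoxy-4-{(2R)-1-[3-methoxy-4-(methoxymethoxy)phenyl]propan-2-yl}cyclohexa-2,5-dien-1-one
Conditions: 2,2'-[(2-iodo-1,3-phenylene)bis(oxy)]bis(N-mesitylpropanamide) (10 mol %, enantiomer giving 4S, both available from lactate), mCPBA (1.3 equiv), MeOH (25 equiv), CH2Cl2, −20 °C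
Reagents that add atoms: methanol, CO
Why: Proposed new method: catalyst-controlled intermolecular para-methoxylative dearomatisation, in which mCPBA oxidises the C2-symmetric lactamide iodoarene to its λ3-iodane, the phenol oxygen of 19 exchanges onto iodine, stereoelectronics hold the O–I bond perpendicular to the ring so that the iodane sits on one face, the ortho-allyl/ortho-H difference plus the hydrogen-bond-folded chiral arms favour one of the two perpendicular rotamers, and MeOH attacks C4 (best stabilised by the adjacent OMe and the alkyl group) anti to the leaving aryl iodide in a concerted vinylogous SN2′ event in weakly ionising CH2Cl2, which sets (4S) over the weak bias of C8; the closest known reaction types are the achiral PhI(OAc)2/MeOH para-quinol ether synthesis and the chiral iodoarene/mCPBA-catalysed enantioselective spirolactonisation and para-hydroxylation of phenols.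

Step 15
Reactants: 20 MOM-protected dienone
Product: 21 (4S)-4-[(2R)-1-(4-hydroxy-3-methoxyphenyl)propan-2-yl]-4,5-dimethoxy-2-(prop-2-en-1-yl)cyclohexa-2,5-dien-1-one (target)
Conditions: NaHSO4·SiO2, CH2Cl2 (wet), rt
Reagents that add atoms: none
Why: Mild heterogeneous acid hydrolysis selective for phenolic MOM acetals stays below the acidity needed for dienone–phenol rearrangement or for ionising the C4–OMe bond, so both stereocentres are kept.

**Compound list**
1 | catechol | Oc1ccccc1O | starting material
2 | 2-methoxyphenol | COc1ccccc1O | intermediate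
3 | 4-bromo-2-methoxyphenol | COc1cc(Br)ccc1O | intermediate
4 | 4-bromo-2-methoxy-1-(methoxymethoxy)benzene | COCOc1ccc(Br)cc1OC | intermediate
5 | propene | C=CC | starting material
6 | (S)-1,2-bis(4,4,5,5-tetramethyl-1,3,2-dioxaborolan-2-yl)propane | CC1(C)OB(OC1(C)C)[C@@H](C)CB1OC(C)(C)C(C)(C)O1 | intermediate
7 | (S)-2-{1-[3-methoxy-4-(methoxymethoxy)phenyl]propan-2-yl}-4,4,5,5-tetramethyl-1,3,2-dioxaborolane | CC1(C)OB(OC1(C)C)[C@@H](C)Cc1ccc(OCOC)c(OC)c1 | intermediate
8 | potassium (S)-trifluoro{1-[3-methoxy-4-(methoxymethoxy)phenyl]propan-2-yl}borate | [K+].F[B-](F)(F)[C@@H](C)Cc1ccc(OCOC)c(OC)c1 | intermediate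
9 | resorcinol | Oc1cccc(O)c1 | starting material
10 | 3-methoxyphenol | COc1cccc(O)c1 | intermediate
11 | 4-chloro-3-methoxyphenol | COc1cc(O)ccc1Cl | intermediate
12 | allyl bromide | C=CCBr | starting material
13 | 4-(allyloxy)-1-chloro-2-methoxybenzene | C=CCOc1ccc(Cl)c(OC)c1 | intermediate
14 | 6-allyl-4-chloro-3-methoxycyclohexa-2,4-dien-1-one (racemic, not isolated) | C=CCC1C=C(Cl)C(OC)=CC1=O | intermediate
15 | 2-allyl-4-chloro-5-methoxyphenol | C=CCc1cc(Cl)c(OC)cc1O | intermediate
16 | (2-allyl-4-chloro-5-methoxyphenoxy)triisopropylsilane | C=CCc1cc(Cl)c(OC)cc1O[Si](C(C)C)(C(C)C)C(C)C | intermediate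
17 | (S)-{1-[3-methoxy-4-(methoxymethoxy)phenyl]propan-2-yl}boronic acid (not isolated) | OB(O)[C@@H](C)Cc1ccc(OCOC)c(OC)c1 | intermediate
18 | (R)-{2-allyl-5-methoxy-4-[1-(3-methoxy-4-(methoxymethoxy)phenyl)propan-2-yl]phenoxy}triisopropylsilane | C=CCc1cc([C@H](C)Cc2ccc(OCOC)c(OC)c2)c(OC)cc1O[Si](C(C)C)(C(C)C)C(C)C | intermediate
19 | (R)-2-allyl-5-methoxy-4-{1-[3-methoxy-4-(methoxymethoxy)phenyl]propan-2-yl}phenol | C=CCc1cc([C@H](C)Cc2ccc(OCOC)c(OC)c2)c(OC)cc1O | intermediate
20 | (4S)-2-allyl-4,5-dimethoxy-4-{(2R)-1-[3-methoxy-4-(methoxymethoxy)phenyl]propan-2-yl}cyclohexa-2,5-dien-1-one | C=CCC1=C[C@@](OC)([C@H](C)Cc2ccc(OCOC)c(OC)c2)C(OC)=CC1=O | intermediate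
21 | (4S)-4-[(2R)-1-(4-hydroxy-3-methoxyphenyl)propan-2-yl]-4,5-dimethoxy-2-(prop-2-en-1-yl)cyclohexa-2,5-dien-1-one | C=CCC1=C[C@@](OC)([C@H](C)Cc2ccc(O)c(OC)c2)C(OC)=CC1=O | target

**Totals**
Total step count: 15.
Longest linear sequence: 9 (steps 1, 2, 3, 5, 6, 12, 13, 14, 15). The resorcinol arm, steps 7–11 followed by 12–15, is equally long.

**Three steps most likely to fail**

Step 12.
- Risks:
  - The electron-rich, ortho-methoxy chloride 16 may add to Pd slowly.
  - The homobenzylic alkyl-Pd species may undergo β-hydride elimination, which costs ee or gives the benzylic isomer.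
  - Pd–H may move the allyl double bond into conjugation.
- The fallback uses known chemistry. It sets C8 by asymmetric hydrogenation instead of stereospecific coupling and installs the allyl group afterwards. It sets out from 4, 11 and 12 and comes back at 19.
- Sonogashira coupling of 4 with propyne (PdCl2(PPh3)2, CuI, Et3N) gives 2-methoxy-1-(methoxymethoxy)-4-(prop-1-yn-1-yl)benzene F1.
- Cu-catalysed syn-hydroboration (CuCl, Xantphos, NaOt-Bu, B2pin2, MeOH) puts boron on the methyl-bearing carbon and gives the (Z)-alkenyl pinacol boronate F2.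
- sp2–sp2 Suzuki coupling of F2 with unprotected 11 (Pd(OAc)2, SPhos, K3PO4, dioxane/H2O) gives the (E)-α-methylstilbene phenol F3.
- Ir–PHOX/BArF hydrogenation (50 bar H2, CH2Cl2, ligand enantiomer chosen for R) gives the (R)-diarylpropane phenol F4.
- O-allylation with 12 (K2CO3, acetone) gives the (R)-aryl allyl ether F5.
- Claisen rearrangement of F5 (PhNEt2, 195 °C) gives 19. The sec-alkyl group now buttresses the methoxy group and steers the regiochemistry.

Step 14 (the proposed new step).
- Risk: a dissociative phenoxenium pathway would erase catalyst control, so the dr could be low or have the wrong sense.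
- The fallback uses known chemistry. It gives up reagent control and relies on separation and recycling. It sets out from 19 and comes back at 20.
- Stoichiometric PhI(OAc)2 in MeOH at 0 °C (or anodic oxidation in MeOH) gives roughly equal amounts of 20 and the (4R)-epimeric dienone F6.
- The two epimers are separated by chromatography or preparative HPLC.
- F6 is returned to 19 by reductive rearomatisation with Zn in AcOH and resubmitted.

Step 15.
- Risk: even mild acid could trigger alkyl migration (dienone–phenol rearrangement) or attack of the freed guaiacyl ring on the dienone.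
- The fallback swaps the protecting group at the robust arene stage, so the last step is a mild methanolysis. It sets out from 18 and comes back at 21.
- Catalytic HCl in MeOH at 45 °C removes the MOM group and gives the ring-A phenol TIPS ether F7.
- Ac2O in pyridine gives the aryl acetate TIPS ether F8.
- HF·pyridine in THF gives the ring-B phenol acetate F9.
- Dearomatisation as in step 14 gives the dienone acetate F10.
- K2CO3 in MeOH at 0 °C gives 21.

**Further compounds**
F1 | step 12 | 2-methoxy-1-(methoxymethoxy)-4-(prop-1-yn-1-yl)benzene | CC#Cc1ccc(OCOC)c(OC)c1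
F2 | step 12 | (Z)-2-{1-[3-methoxy-4-(methoxymethoxy)phenyl]prop-1-en-2-yl}-4,4,5,5-tetramethyl-1,3,2-dioxaborolane | C/C(B1OC(C)(C)C(C)(C)O1)=C\c1ccc(OCOC)c(OC)c1
F3 | step 12 | (E)-3-methoxy-4-{1-[3-methoxy-4-(methoxymethoxy)phenyl]prop-1-en-2-yl}phenol | C/C(c1ccc(O)cc1OC)=C\c1ccc(OCOC)c(OC)c1
F4 | step 12 | (R)-3-methoxy-4-{1-[3-methoxy-4-(methoxymethoxy)phenyl]propan-2-yl}phenol | Oc1ccc([C@H](C)Cc2ccc(OCOC)c(OC)c2)c(OC)c1
F5 | step 12 | (R)-4-(allyloxy)-2-methoxy-1-{1-[3-methoxy-4-(methoxymethoxy)phenyl]propan-2-yl}benzene | C=CCOc1ccc([C@H](C)Cc2ccc(OCOC)c(OC)c2)c(OC)c1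
F6 | step 14 | (4R)-2-allyl-4,5-dimethoxy-4-{(2R)-1-[3-methoxy-4-(methoxymethoxy)phenyl]propan-2-yl}cyclohexa-2,5-dien-1-one | C=CCC1=C[C@](OC)([C@H](C)Cc2ccc(OCOC)c(OC)c2)C(OC)=CC1=O
F7 | step 15 | (R)-4-{2-[5-allyl-2-methoxy-4-(triisopropylsilyloxy)phenyl]propyl}-2-methoxyphenol | C=CCc1cc([C@H](C)Cc2ccc(O)c(OC)c2)c(OC)cc1O[Si](C(C)C)(C(C)C)C(C)C
F8 | step 15 | (R)-4-{2-[5-allyl-2-methoxy-4-(triisopropylsilyloxy)phenyl]propyl}-2-methoxyphenyl acetate | C=CCc1cc([C@H](C)Cc2ccc(OC(C)=O)c(OC)c2)c(OC)cc1O[Si](C(C)C)(C(C)C)C(C)C
F9 | step 15 | (R)-4-[2-(5-allyl-4-hydroxy-2-methoxyphenyl)propyl]-2-methoxyphenyl acetate | C=CCc1cc([C@H](C)Cc2ccc(OC(C)=O)c(OC)c2)c(OC)cc1O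
F10 | step 15 | 4-{(2R)-2-[(1S)-3-allyl-1,6-dimethoxy-4-oxocyclohexa-2,5-dien-1-yl]propyl}-2-methoxyphenyl acetate | C=CCC1=C[C@@](OC)([C@H](C)Cc2ccc(OC(C)=O)c(OC)c2)C(OC)=CC1=O
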